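**Retrosynthetic overview**
1. The CH2 bridge between C5 of ring A (the aromatic ring) and C6 of ring B (the gem-dimethyl cyclohexadienone) is cut last. Ring A is delivered as Mannich base 12, an ortho-quinone methide donor, and ring B as acetylfilicinic acid 14.
2. Ring B needs no ring construction: 14 comes from 2,4,6-trihydroxyacetophenone 13 by geminal C-dimethylation with dearomatisation.
3. The strategy rests on ring A: the propanoyl-bearing carbon C1 stands between the oxygen-bearing carbons C2 and C6, with the third oxygen at C4. The C1–C(=O) bond and one flanking C–O bond are made together by insertion of 3,5-dimethoxybenzyne (from 7) into the acyl–oxygen bond of propanoic acid 8, giving 10; the remaining ortho methyl ether is then cleaved.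
4. Aryne precursor 7 comes from symmetrical 3,5-dimethoxyphenol 1 by carbamate-directed ortho-silylation and exchange of the carbamate for a triflate.
5. No ring is formed anywhere in the route; both six-membered rings are carried in from aromatic starting materials.

Key step: step 4

Remark: ring B of the target is drawn as one enol tautomer of a freely equilibrating triketone system; the compound has no stereocenter, so no stereocontrol is needed.

**Route**

Step 1
Reactants: 1 3,5-dimethoxyphenol
Product: 2 3,5-dimethoxyphenyl N-(propan-2-yl)carbamate
Conditions: i-PrNCO, Et3N (cat.), CH2Cl2, rt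
Reagents that add atoms: isopropyl isocyanate, CC(C)N=C=O
Why: Base-catalysed addition of the phenol to the isocyanate (carbamoylation) should install an N–H carbamate that is a strong ortho-directing group and can later be removed under mild base.

Step 2
Reactants: 2 3,5-dimethoxyphenyl N-(propan-2-yl)carbamate
Product: 5 3,5-dimethoxy-2-(trimethylsilyl)phenyl N-(propan-2-yl)carbamate, via N-silyl carbamate 3 (not isolated), via C-silylated N-silyl carbamate 4 (not isolated)
Conditions: TBSOTf, TMEDA, Et2O, 0 °C to rt; n-BuLi, TMEDA, −78 °C; Me3SiCl, −78 °C to rt; sat. aq. NaHSO4, 0 °C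
Reagents that add atoms: chlorotrimethylsilane, C[Si](C)(C)Cl; tert-butyldimethylsilyl trifluoromethanesulfonate, CC(C)(C)[Si](C)(C)OS(=O)(=O)C(F)(F)F (its silyl group is carried only by 3 and 4)
Why: Directed ortho-metalation of the transiently N-silylated carbamate should occur at C2, where the carbamate and a methoxy group cooperate (C2 and C6 are equivalent by symmetry, and the site between the two weaker methoxy directors is disfavoured), the aryllithium is trapped by Me3SiCl at −78 °C before any anionic ortho-Fries shift, and the brief cold acidic work-up removes the labile N-silyl group while sparing the aryl–silicon bond.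

Step 3
Reactants: 5 3,5-dimethoxy-2-(trimethylsilyl)phenyl N-(propan-2-yl)carbamate
Product: 7 3,5-dimethoxy-2-(trimethylsilyl)phenyl trifluoromethanesulfonate, via silylphenol 6 (not isolated)
Conditions: Et2NH, DBU, MeCN, 40 °C; then PhNTf2, rt
Reagents that add atoms: N-phenylbis(trifluoromethanesulfonimide), O=S(=O)(N(c1ccccc1)S(=O)(=O)C(F)(F)F)C(F)(F)F
Why: DBU deprotonates the carbamate N–H and an E1cB elimination releases the aryloxide and isopropyl isocyanate (scavenged by Et2NH as a urea), after which the aryloxide is triflated in the same flask by the mild triflyl donor, so the acid-sensitive electron-rich arylsilane never meets acid or strong nucleophile.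

Step 4
Reactants: 7 3,5-dimethoxy-2-(trimethylsilyl)phenyl trifluoromethanesulfonate; 8 propanoic acid
Product: 10 1-(2-hydroxy-4,6-dimethoxyphenyl)propan-1-one, via 3,5-dimethoxybenzyne 9 (not isolated)
Conditions: CsF (4 equiv), 8 (1.2 equiv), THF, 125 °C, sealed tube
Reagents that add atoms: none
Why: Fluoride attacks silicon and triflate leaves, giving aryne 9 with its triple bond between the former C–Si and C–OTf carbons; the methoxy group on the carbon next to the former silyl carbon polarises and distorts the triple bond, so caesium propanoate adds through oxygen at the far aryne carbon and the aryl anion develops beside that methoxy group. The anion then attacks the neighbouring ester carbonyl to give a four-membered alkoxide that opens to the phenoxide of the ortho-hydroxy ketone (an anionic Fries-type 1,3-acyl shift), so the C–O and C–C(=O) bonds of ring A form in one operation. The closest known reaction type is the fluoride-triggered insertion of arynes from ortho-silylaryl triflates into the acyl–oxygen bond of carboxylic acids, which with 3-methoxybenzyne gives 2-hydroxy-6-methoxyaryl ketones. No ring is closed permanently (the four-membered intermediate is transient) and no stereocenter is formed. The step needs regioselective addition to the unsymmetrical aryne and acyl transfer that outruns protonation of the aryl anion: the first is secured by the inductive effect of the flanking methoxy group, the second by the high temperature, the ethereal solvent and the absence of a large excess of acid.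

Step 5
Reactants: 10 1-(2-hydroxy-4,6-dimethoxyphenyl)propan-1-one
Product: 11 1-(2,6-dihydroxy-4-methoxyphenyl)propan-1-one
Conditions: AlCl3 (4 equiv), CH2Cl2, 0 °C to reflux; then ice-cold 1 M HCl
Reagents that add atoms: none
Why: Chelation-directed ether cleavage: aluminium bound to the ketone oxygen activates the methyl ether ortho to the carbonyl for chloride attack at the methyl group, and an excess of AlCl3 is chosen because it is known to clear both ortho ethers of 2,6-dimethoxyaryl carbonyl compounds, whereas the para ether has no such assistance and should survive.

Step 6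
Reactants: 11 1-(2,6-dihydroxy-4-methoxyphenyl)propan-1-one
Product: 12 1-{3-[(dimethylamino)methyl]-2,6-dihydroxy-4-methoxyphenyl}propan-1-one
Conditions: Me2N=CH2+ I− (Eschenmoser's salt, 1.0 equiv), K2CO3 (1.0 equiv), MeCN, 0 °C to rt
Reagents that add atoms: N,N-dimethylmethylideneammonium iodide (Eschenmoser's salt), C=[N+](C)C.[I-]
Why: Mannich-type aminomethylation of the phenoxide by the preformed iminium ion occurs ortho to a hydroxyl group at one of the two equivalent free ring positions, and one equivalent of a formaldehyde-free reagent limits bis-aminomethylation and rules out methylene-bridged homodimers.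

Step 7
Reactants: 13 2,4,6-trihydroxyacetophenone
Product: 14 2-acetyl-3,5-dihydroxy-4,4-dimethylcyclohexa-2,5-dien-1-one (acetylfilicinic acid)
Conditions: NaOMe (3 equiv), MeI (2.1 equiv), MeOH, 0 °C to rt; then 1 M HCl
Reagents that add atoms: iodomethane, CI
Why: Classical C-alkylation of an acylphloroglucinol polyanion, in which the second methylation at the already methylated ring carbon dearomatises the ring to the gem-dimethyl triketone, with limited MeI holding back the tri- and tetramethylated by-products that are removed by chromatography.

Step 8
Reactants: 12 1-{3-[(dimethylamino)methyl]-2,6-dihydroxy-4-methoxyphenyl}propan-1-one; 14 2-acetyl-3,5-dihydroxy-4,4-dimethylcyclohexa-2,5-dien-1-one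
Product: 16 2-acetyl-6-[(2,4-dihydroxy-6-methoxy-3-propanoylphenyl)methyl]-3,5-dihydroxy-4,4-dimethylcyclohexa-2,5-dien-1-one, via ortho-quinone methide 15 (not isolated)
Conditions: 14 (1.5 equiv), 1,4-dioxane, 100 °C, N2
Reagents that add atoms: none
Why: The acidic trione protonates the Mannich base, thermal loss of Me2NH gives ortho-quinone methide 15, and conjugate addition of the only C–H enol carbon of 14 (C6) followed by rearomatisation forms the CH2 bridge, a known Mannich-base alkylation of 1,3-dicarbonyl compounds in which the excess of 14 suppresses self-condensation of 12.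

**Compound list**
1 | 3,5-dimethoxyphenol | COc1cc(O)cc(OC)c1 | starting material
2 | 3,5-dimethoxyphenyl N-(propan-2-yl)carbamate | COc1cc(OC)cc(OC(=O)NC(C)C)c1 | intermediate
3 | 3,5-dimethoxyphenyl N-(tert-butyldimethylsilyl)-N-(propan-2-yl)carbamate (not isolated) | COc1cc(OC)cc(OC(=O)N(C(C)C)[Si](C)(C)C(C)(C)C)c1 | intermediate
4 | 3,5-dimethoxy-2-(trimethylsilyl)phenyl N-(tert-butyldimethylsilyl)-N-(propan-2-yl)carbamate (not isolated) | COc1cc(OC)c([Si](C)(C)C)c(OC(=O)N(C(C)C)[Si](C)(C)C(C)(C)C)c1 | intermediate
5 | 3,5-dimethoxy-2-(trimethylsilyl)phenyl N-(propan-2-yl)carbamate | COc1cc(OC)c([Si](C)(C)C)c(OC(=O)NC(C)C)c1 | intermediate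
6 | 3,5-dimethoxy-2-(trimethylsilyl)phenol (not isolated) | COc1cc(O)c([Si](C)(C)C)c(OC)c1 | intermediate
7 | 3,5-dimethoxy-2-(trimethylsilyl)phenyl trifluoromethanesulfonate | COc1cc(OC)c([Si](C)(C)C)c(OS(=O)(=O)C(F)(F)F)c1 | intermediate
8 | propanoic acid | CCC(=O)O | starting material
9 | 3,5-dimethoxybenzyne (1,2-didehydro-3,5-dimethoxybenzene, not isolated) | COC1=CC#CC(OC)=C1 | intermediate
10 | 1-(2-hydroxy-4,6-dimethoxyphenyl)propan-1-one | CCC(=O)c1c(O)cc(OC)cc1OC | intermediate
11 | 1-(2,6-dihydroxy-4-methoxyphenyl)propan-1-one | CCC(=O)c1c(O)cc(OC)cc1O | intermediate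
12 | 1-{3-[(dimethylamino)methyl]-2,6-dihydroxy-4-methoxyphenyl}propan-1-one | CCC(=O)c1c(O)cc(OC)c(CN(C)C)c1O | intermediate
13 | 2,4,6-trihydroxyacetophenone | CC(=O)c1c(O)cc(O)cc1O | starting material
14 | 2-acetyl-3,5-dihydroxy-4,4-dimethylcyclohexa-2,5-dien-1-one (acetylfilicinic acid) | CC(=O)C1=C(O)C(C)(C)C(O)=CC1=O | intermediate
15 | 3-hydroxy-5-methoxy-6-methylidene-2-propanoylcyclohexa-2,4-dien-1-one (not isolated) | CCC(=O)C1=C(O)C=C(OC)C(=C)C1=O | intermediate
16 | 2-acetyl-6-[(2,4-dihydroxy-6-methoxy-3-propanoylphenyl)methyl]-3,5-dihydroxy-4,4-dimethylcyclohexa-2,5-dien-1-one | CCC(=O)c1c(O)cc(OC)c(CC2=C(O)C(C)(C)C(O)=C(C(C)=O)C2=O)c1O | target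

**Step count**
Total steps: 8. Longest linear sequence: 7 (steps 1, 2, 3, 4, 5, 6 and 8); step 7 is a one-step side branch.

**Steps most likely to fail**

Step 4. The aryl anion may be protonated before the acyl group migrates, leaving the aryl ester, or the product phenoxide may add to a second aryne, so that little ketone is obtained. The fallback sets out from 1 and comes back at 10. Compound 1 would be O-acylated with propanoyl chloride (Et3N, CH2Cl2, 0 °C) to 3,5-dimethoxyphenyl propanoate F1. F1 would then undergo a Fries rearrangement (BF3·OEt2, 90 °C, then aqueous work-up to break the boron chelate), in which chelation of the Lewis acid between the phenol oxygen and the ketone should favour migration to the position ortho to the phenol and give 10.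

Step 8. The quinone methide may be captured by a second molecule of 12 or by the free ring position of the product, and the liberated amine may scramble the methylene bridge between the two ring types, giving symmetrical dimers. The fallback sets out from 11 and comes back at 16. Compound 11 would be formylated at its free ring position (Rieche formylation: Cl2CHOMe, TiCl4, CH2Cl2, 0 °C) to 2,4-dihydroxy-6-methoxy-3-propanoylbenzaldehyde F2. F2, 14 and Hantzsch ester with catalytic L-proline in CH2Cl2 at rt would then undergo Knoevenagel condensation to the arylidene trione F3 (not isolated, alkene geometry of no consequence), which is reduced in the same flask by hydride transfer from the Hantzsch ester to 16 (organocatalytic reductive alkylation of a cyclic 1,3-dione).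

Step 5. The cleavage may stall at the aluminium chelate of the existing phenol, leaving the second ortho ether untouched, or it may run on to the para ether. The fallback sets out from 10 and comes back at 11. Compound 10 would be demethylated exhaustively (BBr3, excess, CH2Cl2, −78 °C to rt) to 1-(2,4,6-trihydroxyphenyl)propan-1-one F4. F4 would then be methylated with one equivalent of Me2SO4 (K2CO3, acetone, rt); the 4-hydroxyl is the only one not hydrogen-bonded to the ketone and the most acidic, so it should react first and give 11.

**Further compounds**
F1 | step 4 | 3,5-dimethoxyphenyl propanoate | CCC(=O)Oc1cc(OC)cc(OC)c1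
F2 | step 8 | 2,4-dihydroxy-6-methoxy-3-propanoylbenzaldehyde | CCC(=O)c1c(O)cc(OC)c(C=O)c1O
F3 | step 8 | 2-acetyl-6-[(2,4-dihydroxy-6-methoxy-3-propanoylphenyl)methylidene]-3-hydroxy-4,4-dimethylcyclohex-2-ene-1,5-dione (E/Z not controlled) | CCC(=O)c1c(O)cc(OC)c(C=C2C(=O)C(C)(C)C(O)=C(C(C)=O)C2=O)c1O
F4 | step 5 | 1-(2,4,6-trihydroxyphenyl)propan-1-one | CCC(=O)c1c(O)cc(O)cc1O
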